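The closed, stirred vessel starts with free monomer and a small charge of initiator, and the chain length in it can be written with two fractions of the charge.

- alpha: free monomer 2 M; initiator 1 mol%; the very flask that is asked about, followed so far
- flask: free monomer 2.0 M; initiator 1 mol%; time 8.0 h

- alpha (time / min: monomer in chains / %, free monomer / %): 5.00: 0.4, 98.1; 12.0: 1.4, 97.2; 25.0: 2.1, 93.3; 40.0: 4.1, 89.3; 50.0: 6.8, 86.3; 60.0: 8.0, 81.2; 80.0: 14.0, 73.7

(readings scatter by 0.5 percentage points)

- the average divides the monomer in chains by the number of chains begun, living and dead together
- steps that have been proposed: free monomer -> uncatalysed product; free monomer + initiator -> living end + monomer in chains; free monomer + living end -> monomer in chains + living end; monomer in chains -> over-reaction product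
- the earlier runs do not show the number of chains; that part of a forecast is a guess

- whether the average number of monomer units in a chain (chains begun, living or dead) reaches 80 by 8.0 h (yes / no)
- average number of monomer units in a chain (chains begun, living or dead) at 8.0 h

The charge ratio, here 100, is the units of free monomer charged per initiator charged. It enters thus:

length = charge ratio × fraction of the monomer in chains ÷ fraction of the initiator used

With growth of chains on its own and every initiator begun, both fractions would tend to one, and the length would be the charge ratio, more than the 80 wanted.

Now add the uncatalysed loss. At 80.0 min the alpha readings put 53.2 % of the lost free monomer into chains, a selectivity that carries their scatter. Taken as it stands, with the free monomer fully reacted and every initiator used, it gives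

charge ratio × selectivity = 53.2

which is less than the length wanted.

Last comes the beginning of chains. From 40.0 min to 80.0 min in the alpha run the time doubles, yet monomer in chains grows 3.41-fold, a reading that points to chains still being begun. Joining the ends, with the free monomer fully reacted at that selectivity, the wanted length needs at most 66.5 % of the initiator used. The readings do not show that fraction, so this reckoning gives a condition, and a yes from it is a guess.

The forecast says yes, with a length of 140: “Only about 40–55% of the initiator has started chains”.

The flask gives yes, with a length of 94.1.

    free monomer → uncatalysed product (k = 2.70 × 10⁻⁵ /s)
    free monomer + initiator → living end + monomer in chains (k = 6.00 × 10⁻⁵ /M/s)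
    free monomer + living end → monomer in chains + living end, rate k3*[living end]*[free monomer] (k = 0.00740 /M/s)
    monomer in chains → over-reaction product (k = 2.80 × 10⁻⁷ /s)

At 8.00 h, 28 % of the initiator is left, so 71.6 % has been used, against the forecast's 40 to 55 %. The charge ratio with 67.4 % of the monomer in chains and that fraction returns 94.1. At 0.800 h, with 6.14 % in chains and 72.3 % of the initiator left, it returns 22.1, and the flask then stands at 22.1.

(The data were generated by integration for substances that don't exist; noise was put on by code.)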